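**Strategy.** The quinone ring (C1, C2, C3, C4, C4a, C8a) is disconnected to a four-membered ring. The twofold-symmetric 3,6-bis(methoxymethoxy)benzocyclobutene-1,2-dione takes up the acetylide of (R)-6-methylhept-5-en-1-yn-3-ol. Thermolysis of the resulting 2-alkynyl-2-hydroxybenzocyclobutenone (Moore rearrangement) inserts the two alkyne carbons as C2 and C3 and gives the naphthoquinone directly at the quinone oxidation level. The step exploits the symmetric 5,8-dioxygenated benzo ring (C5–C8), which makes both dione carbonyls equivalent and the C2/C3 placement unambiguous. The C1' carbinol stereocentre, set beforehand by asymmetric ynone reduction, lies outside the reacting system. Acidic unmasking gives the naphthazarin; selective side-chain acylation finishes the target.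

Key step: step 11

Assumption: 3,4-dimethylpent-3-enoic acid is treated as not commercially available and is made in steps 13–14; the target is one of the rapidly interconverting naphthazarin tautomers and is drawn as given.

**Step 1**
Reactants: 1 2-bromo-1,4-dimethoxybenzene; 2 1,1-diethoxyethene
Product: 4 3,6-dimethoxybenzocyclobutenone, via benzocyclobutenone diethyl ketal 3 (not isolated)
Conditions: NaNH2 (3 equiv), THF, 65 °C; then 1 M HCl, THF, rt
Reagents that add atoms: water, O
Why: NaNH2 removes H-3 (flanked by Br and OMe) and bromide leaves to give the symmetric 3,6-dimethoxybenzyne, which should undergo the aryne–ketene acetal [2+2] cycloaddition to a single ketal 3 that dilute acid hydrolyses to the strained ketone.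

**Step 2**
Reactants: 4 3,6-dimethoxybenzocyclobutenone
Product: 5 2,2-dibromo-3,6-dimethoxybenzocyclobutenone
Conditions: NBS (2.2 equiv), AIBN (cat.), PhCF3, 85 °C, hν
Reagents that add atoms: N-bromosuccinimide, O=C1CCC(=O)N1Br
Why: Wohl–Ziegler bromination, in which the ring CH2 is both benzylic and α to the carbonyl so both hydrogens should be replaced, while non-polar radical conditions disfavour electrophilic bromination of the carbonyl-deactivated arene.

**Step 3**
Reactants: 5 2,2-dibromo-3,6-dimethoxybenzocyclobutenone
Product: 6 3,6-dimethoxybenzocyclobutene-1,2-dione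
Conditions: conc. H2SO4, 50 °C; then ice/H2O
Reagents that add atoms: water, O
Why: Acid-mediated hydrolysis of the α,α-dibromo ketone to the 1,2-dione, the usual closing step of benzocyclobutenedione syntheses; aryl methyl ethers are stable to it.

**Step 4**
Reactants: 6 3,6-dimethoxybenzocyclobutene-1,2-dione
Product: 7 3,6-dihydroxybenzocyclobutene-1,2-dione
Conditions: BBr3 (3 equiv), CH2Cl2, −78 → 0 °C; H2O
Reagents that add atoms: none
Why: BBr3 ether cleavage assisted by the neighbouring carbonyls, carried out on a robust achiral intermediate so that no methyl ether has to be removed later beside the acid-sensitive side chain.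

**Step 5**
Reactants: 7 3,6-dihydroxybenzocyclobutene-1,2-dione
Product: 8 3,6-bis(methoxymethoxy)benzocyclobutene-1,2-dione
Conditions: MOMCl (3 equiv), i-Pr2NEt (4 equiv), CH2Cl2, 0 °C → rt, Ar
Reagents that add atoms: chloromethyl methyl ether, COCCl
Why: O-alkylation of the acidic phenols gives acetal ethers that should survive organolithium addition and thermolysis and later come off under mild acid because of the peri carbonyls.

**Step 6**
Reactants: 9 4-methylpent-3-enoic acid
Product: 11 N-methoxy-N,4-dimethylpent-3-enamide, via acyl imidazolide 10 (not isolated)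
Conditions: CDI, CH2Cl2, rt; then MeNH(OMe)·HCl, rt
Reagents that add atoms: N,O-dimethylhydroxylamine hydrochloride, CNOC.Cl
Why: Weinreb amide formation through the acyl imidazolide avoids acid chloride/base conditions that could move the β,γ-double bond into conjugation.

**Step 7**
Reactants: 11 N-methoxy-N,4-dimethylpent-3-enamide; 12 ethynyl(trimethyl)silane
Product: 14 6-methyl-1-(trimethylsilyl)hept-5-en-1-yn-3-one, via lithium (trimethylsilyl)acetylide 13 (not isolated)
Conditions: n-BuLi, THF, −78 °C; then 11, −78 → −20 °C; cold sat. NH4Cl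
Reagents that add atoms: none
Why: Weinreb ketone synthesis, in which the stable N-methoxy-N-methyl chelate prevents over-addition of the acetylide and releases the ynone only on cold quench.

**Step 8**
Reactants: 14 6-methyl-1-(trimethylsilyl)hept-5-en-1-yn-3-one
Product: 15 (3R)-6-methyl-1-(trimethylsilyl)hept-5-en-1-yn-3-ol
Conditions: Ru(p-cymene)[(R,R)-TsDPEN] (amido complex, 1 mol %), i-PrOH, rt
Reagents that add atoms: none
Why: Noyori asymmetric transfer hydrogenation of an α,β-acetylenic ketone, in which the (R,R)-catalyst differentiates alkynyl from alkyl and should deliver hydride to give the (R)-propargylic alcohol under base-free conditions that leave the skipped enone unisomerised.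

**Step 9**
Reactants: 15 (3R)-6-methyl-1-(trimethylsilyl)hept-5-en-1-yn-3-ol
Product: 16 (3R)-6-methylhept-5-en-1-yn-3-ol
Conditions: K2CO3 (cat.), MeOH, 0 °C → rt
Reagents that add atoms: none
Why: Base-catalysed methanolysis of the C(sp)–Si bond frees the terminal alkyne without touching the carbinol stereocentre.

**Step 10**
Reactants: 16 (3R)-6-methylhept-5-en-1-yn-3-ol; 8 3,6-bis(methoxymethoxy)benzocyclobutene-1,2-dione
Product: 18 2-hydroxy-2-[(3R)-3-hydroxy-6-methylhept-5-en-1-yn-1-yl]-3,6-bis(methoxymethoxy)benzocyclobuten-1(2H)-one, via dilithiated alkynol 17 (not isolated)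
Conditions: n-BuLi (2.1 equiv per 16), THF, −78 → −30 °C; then added to 8, THF, −78 °C; sat. NH4Cl, −78 °C
Reagents that add atoms: none
Why: 1,2-Addition of the acetylide terminus of the dianion to one carbonyl of the symmetric dione should stop at mono-addition because the new alkoxide deactivates the neighbouring ketone; the tertiary carbinol centre forms as both epimers, which is irrelevant because it becomes a carbonyl carbon in step 11.

**Step 11**
Reactants: 18 2-hydroxy-2-[(3R)-3-hydroxy-6-methylhept-5-en-1-yn-1-yl]-3,6-bis(methoxymethoxy)benzocyclobuten-1(2H)-one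
Product: 20 2-[(1R)-1-hydroxy-4-methylpent-3-en-1-yl]-5,8-bis(methoxymethoxy)naphthalene-1,4-dione, via o-quinoid enynyl ketene 19 (not isolated)
Conditions: p-xylene (0.01 M, degassed), 140 °C, Ar
Reagents that add atoms: none
Why: Heating should open the four-membered ring of 18 by conrotatory 4π-electrocyclic cleavage of the C(=O)–C(OH) bond, the hydroxyl rotating outward so that the alkynyl group lies next to the o-quinoid ketene 19; the ketene carbon then bonds to the distal alkyne carbon, which re-aromatises the benzo ring and gives an aryl σ/phenoxyl diradical that collapses to the quinone by transfer of the former hydroxyl hydrogen to C3. The closest known reaction type is the Moore rearrangement of 4-alkynyl-4-hydroxycyclobutenones to 1,4-quinones, used here in its benzo-fused form, so that the four ring carbons of the benzocyclobutenone become C1, C4, C4a and C8a and the alkyne carbons become C2 and C3. The one ring closed is the six-membered quinone ring, closed in the 6-endo-dig mode. No stereocentre is created: the carbinol carbon of 18 (either epimer) becomes the C4 carbonyl, and C1' is outside the reacting π-system and keeps its R configuration. The step needs 6-endo over 5-exo closure (which would give an alkylidene-indanedione), and the alkyl-type, non-radical-stabilising substituent on the alkyne should secure it; the side chain position is fixed because the substituted alkyne carbon must bond to the former ketone carbon and the symmetric benzo ring makes either orientation the same compound. Dilute, degassed conditions should suppress intermolecular reactions of the ketene and the diradical.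

**Step 12**
Reactants: 20 2-[(1R)-1-hydroxy-4-methylpent-3-en-1-yl]-5,8-bis(methoxymethoxy)naphthalene-1,4-dione
Product: 21 5,8-dihydroxy-2-[(1R)-1-hydroxy-4-methylpent-3-en-1-yl]naphthalene-1,4-dione
Conditions: 2 M aq. HCl, THF, 0 °C → rt, dark
Reagents that add atoms: none
Why: Acid-catalysed acetal hydrolysis (MOM cleavage), accelerated by the peri quinone carbonyls, should give the naphthazarin without affecting C1' or the trisubstituted alkene under cold, short conditions.

**Step 13**
Reactants: 22 2-bromo-3-methylbut-2-ene; 23 ethyl bromoacetate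
Product: 25 ethyl 3,4-dimethylpent-3-enoate, via Reformatsky reagent 24 (not isolated)
Conditions: 23, Zn (activated), THF, 40 °C; then 22, Pd2(dba)3 (1 mol %), Q-Phos (2 mol %), THF, rt → 50 °C
Reagents that add atoms: none
Why: Reformatsky reagent formation followed by palladium-catalysed Negishi-type coupling of the zinc enolate with the alkenyl bromide forms the C2–C3 bond regiospecifically and so fixes the tetrasubstituted β,γ-double bond.

**Step 14**
Reactants: 25 ethyl 3,4-dimethylpent-3-enoate
Product: 26 3,4-dimethylpent-3-enoic acid
Conditions: LiOH·H2O, THF/H2O, 0 °C; then cold 1 M HCl to pH 3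
Reagents that add atoms: lithium hydroxide, [Li+].[OH-]
Why: Saponification at low temperature, in which the carboxylate resists α-deprotonation so the double bond should stay out of conjugation, and mild acidification avoids lactonisation.

**Step 15**
Reactants: 21 5,8-dihydroxy-2-[(1R)-1-hydroxy-4-methylpent-3-en-1-yl]naphthalene-1,4-dione; 26 3,4-dimethylpent-3-enoic acid
Product: 27 CNP0163639.1
Conditions: DCC (1.3 equiv), DMAP (0.1 equiv), CH2Cl2, 0 °C, dark
Reagents that add atoms: none
Why: Steglich esterification, in which the two phenolic hydroxyls are tied up in hydrogen bonds to the quinone carbonyls so the activated acid should acylate the C1' alcohol selectively, with retention because the C1'–O bond is not broken.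

**Compound list**
1 | 2-bromo-1,4-dimethoxybenzene | COc1ccc(OC)c(Br)c1 | starting material
2 | 1,1-diethoxyethene | C=C(OCC)OCC | starting material
3 | 7,7-diethoxy-2,5-dimethoxybicyclo[4.2.0]octa-1,3,5-triene (benzocyclobutenone diethyl ketal) | CCOC1(OCC)Cc2c(OC)ccc(OC)c21 | intermediate
4 | 3,6-dimethoxybenzocyclobutenone | O=C1Cc2c(OC)ccc(OC)c21 | intermediate
5 | 2,2-dibromo-3,6-dimethoxybenzocyclobutenone | O=C1c2c(OC)ccc(OC)c2C1(Br)Br | intermediate
6 | 3,6-dimethoxybenzocyclobutene-1,2-dione | O=C1C(=O)c2c(OC)ccc(OC)c21 | intermediate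
7 | 3,6-dihydroxybenzocyclobutene-1,2-dione | O=C1C(=O)c2c(O)ccc(O)c21 | intermediate
8 | 3,6-bis(methoxymethoxy)benzocyclobutene-1,2-dione | O=C1C(=O)c2c(OCOC)ccc(OCOC)c21 | intermediate
9 | 4-methylpent-3-enoic acid | CC(C)=CCC(=O)O | starting material
10 | 1-(imidazol-1-yl)-4-methylpent-3-en-1-one (acyl imidazolide) | CC(C)=CCC(=O)n1ccnc1 | intermediate
11 | N-methoxy-N,4-dimethylpent-3-enamide | CC(C)=CCC(=O)N(C)OC | intermediate
12 | ethynyl(trimethyl)silane | C#C[Si](C)(C)C | starting material
13 | lithium (trimethylsilyl)acetylide | [Li]C#C[Si](C)(C)C | intermediate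
14 | 6-methyl-1-(trimethylsilyl)hept-5-en-1-yn-3-one | CC(C)=CCC(=O)C#C[Si](C)(C)C | intermediate
15 | (3R)-6-methyl-1-(trimethylsilyl)hept-5-en-1-yn-3-ol | CC(C)=CC[C@@H](O)C#C[Si](C)(C)C | intermediate
16 | (3R)-6-methylhept-5-en-1-yn-3-ol | CC(C)=CC[C@@H](O)C#C | intermediate
17 | dilithiated (3R)-6-methylhept-5-en-1-yn-3-ol (alkoxide/acetylide) | [Li]C#C[C@H](O[Li])CC=C(C)C | intermediate
18 | 2-hydroxy-2-[(3R)-3-hydroxy-6-methylhept-5-en-1-yn-1-yl]-3,6-bis(methoxymethoxy)benzocyclobuten-1(2H)-one (both C2 epimers) | O=C1c2c(OCOC)ccc(OCOC)c2C1(O)C#C[C@H](O)CC=C(C)C | intermediate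
19 | o-quinoid enynyl ketene from ring opening of 18 | O=C=C1C(OCOC)=CC=C(OCOC)C1=C(O)C#C[C@H](O)CC=C(C)C | intermediate
20 | 2-[(1R)-1-hydroxy-4-methylpent-3-en-1-yl]-5,8-bis(methoxymethoxy)naphthalene-1,4-dione | CC(C)=CC[C@@H](O)C1=CC(=O)c2c(OCOC)ccc(OCOC)c2C1=O | intermediate
21 | 5,8-dihydroxy-2-[(1R)-1-hydroxy-4-methylpent-3-en-1-yl]naphthalene-1,4-dione | CC(C)=CC[C@@H](O)C1=CC(=O)c2c(O)ccc(O)c2C1=O | intermediate
22 | 2-bromo-3-methylbut-2-ene | CC(C)=C(C)Br | starting material
23 | ethyl bromoacetate | CCOC(=O)CBr | starting material
24 | (2-ethoxy-2-oxoethyl)zinc bromide (Reformatsky reagent) | CCOC(=O)C[Zn]Br | intermediate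
25 | ethyl 3,4-dimethylpent-3-enoate | CCOC(=O)CC(C)=C(C)C | intermediate
26 | 3,4-dimethylpent-3-enoic acid | CC(C)=C(C)CC(=O)O | intermediate
27 | CNP0163639.1, (1R)-1-(5,8-dihydroxy-1,4-dioxo-1,4-dihydronaphthalen-2-yl)-4-methylpent-3-en-1-yl 3,4-dimethylpent-3-enoate | CC(C)=CC[C@@H](OC(=O)CC(C)=C(C)C)C1=CC(=O)c2c(O)ccc(O)c2C1=O | target

**Step count.** Total: 15 steps. Longest linear sequence: 9 steps (1, 2, 3, 4, 5, 10, 11, 12, 15).

**Steps most likely to fail**

1. Step 11. Ring opening of the benzo-fused cyclobutenone may be too slow and lead to decomposition at the temperature it needs. The ketene may close in the 5-exo mode. The aryl radical may abstract an allylic hydrogen of the side chain instead of the hydroxyl hydrogen. Fallback (known cobalt-mediated alkyne insertion, which also bypasses step 10): setting out from 8 and 16, the dione 8 is treated with ClCo(PPh3)3 in chlorobenzene, which inserts cobalt into the C(=O)–C(=O) bond to give chlorobis(triphenylphosphine)[3,6-bis(methoxymethoxy)phthaloyl]cobalt(III) F1. Exchange of the phosphines with dimethylglyoxime in pyridine gives the chloro(dimethylglyoxime)(pyridine)[3,6-bis(methoxymethoxy)phthaloyl]cobalt(III) complex F2. Heating F2 with alkynol 16 and CoCl2·6H2O in MeCN at 80 °C inserts the alkyne between the two acyl–cobalt bonds, and reductive elimination should return to the route at 20. The symmetric metallacycle again makes the regiochemistry of insertion irrelevant.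

2. Step 12. Under aqueous acid the freed naphthazarin may ionise at C1', with cyclisation onto the prenyl alkene or erosion of the stereocentre, before both acetals are gone. Fallback (fluoride-labile instead of acid-labile phenol protection): setting out from 7, silylation with TIPSOTf/2,6-lutidine in CH2Cl2 gives 3,6-bis(triisopropylsilyloxy)benzocyclobutene-1,2-dione F3. Addition of the dianion 17 as in step 10 gives the 2-alkynyl-2-hydroxy-3,6-bis(triisopropylsilyloxy)benzocyclobutenone F4, and thermolysis as in step 11 gives 2-[(1R)-1-hydroxy-4-methylpent-3-en-1-yl]-5,8-bis(triisopropylsilyloxy)naphthalene-1,4-dione F5. Et3N·3HF in THF at 0 °C removes the aryl silyl ethers under nearly neutral conditions and comes back to the route at 21.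

3. Step 15. Acylation may spill over to the peri-phenols or stall. Fallback (acylation while the phenols are still blocked): setting out from 20, whose only free hydroxyl is the C1' alcohol, DCC/DMAP coupling with 26 gives (1R)-1-[5,8-bis(methoxymethoxy)-1,4-dioxo-1,4-dihydronaphthalen-2-yl]-4-methylpent-3-en-1-yl 3,4-dimethylpent-3-enoate F6. Chelation-controlled removal of the peri MOM groups with MgBr2·OEt2 in CH2Cl2 at 0 °C, followed by aqueous work-up, comes back to the route at 27. This fallback does not address possible DMAP-promoted migration of the β,γ-double bond of the acid into conjugation.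

**Further compounds**
F1 | step 11 | chlorobis(triphenylphosphine)[3,6-bis(methoxymethoxy)phthaloyl]cobalt(III) | O=C1c2c(OCOC)ccc(OCOC)c2C(=O)[Co-2]1(Cl)([P+](c1ccccc1)(c1ccccc1)c1ccccc1)[P+](c1ccccc1)(c1ccccc1)c1ccccc1
F2 | step 11 | chloro(dimethylglyoxime)(pyridine)[3,6-bis(methoxymethoxy)phthaloyl]cobalt(III) | O=C1c2c(OCOC)ccc(OCOC)c2C(=O)[Co-3]13(Cl)([n+]4ccccc4)[N+](O)=C(C)C(C)=[N+]3O
F3 | step 12 | 3,6-bis(triisopropylsilyloxy)benzocyclobutene-1,2-dione | O=C1C(=O)c2c(O[Si](C(C)C)(C(C)C)C(C)C)ccc(O[Si](C(C)C)(C(C)C)C(C)C)c21
F4 | step 12 | 2-hydroxy-2-[(3R)-3-hydroxy-6-methylhept-5-en-1-yn-1-yl]-3,6-bis(triisopropylsilyloxy)benzocyclobuten-1(2H)-one | O=C1c2c(O[Si](C(C)C)(C(C)C)C(C)C)ccc(O[Si](C(C)C)(C(C)C)C(C)C)c2C1(O)C#C[C@H](O)CC=C(C)C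
F5 | step 12 | 2-[(1R)-1-hydroxy-4-methylpent-3-en-1-yl]-5,8-bis(triisopropylsilyloxy)naphthalene-1,4-dione | CC(C)=CC[C@@H](O)C1=CC(=O)c2c(O[Si](C(C)C)(C(C)C)C(C)C)ccc(O[Si](C(C)C)(C(C)C)C(C)C)c2C1=O
F6 | step 15 | (1R)-1-[5,8-bis(methoxymethoxy)-1,4-dioxo-1,4-dihydronaphthalen-2-yl]-4-methylpent-3-en-1-yl 3,4-dimethylpent-3-enoate | CC(C)=CC[C@@H](OC(=O)CC(C)=C(C)C)C1=CC(=O)c2c(OCOC)ccc(OCOC)c2C1=O
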